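The retrosynthesis removes the two angelates, the C1 carbonyl and the C3 methyl, going back to a C3 ketal and a C8 silyl enol ether, and then cuts the seven-membered ring at C9–C10 and C5–C6.
This double cut is possible because the one-carbon bridges C5 and C10 of the bicyclo[3.1.1]heptane core (six-membered ring C1–C2–C3–C4–C10–C11, cyclobutane C4–C5–C11–C10) are joined a second time by the chain C6–C7–C8–C9; it leaves a bicyclobutane (central bond C5–C10, wings C4 and C11 bridged by C1–C3) and a 2-silyloxydiene.
Forward order: six-membered ring (3-methylcyclohexenone) → dibromocyclopropane → bicyclobutane by carbenoid C–H insertion → seven-membered ring by (4+3) annulation → oxygen at C7, C9, C8 → angelates → C3 methyl alkene → C1 ketone.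
Stereochemistry: the absolute configuration comes from a Corey–Bakshi–Shibata reduction, relayed by anti dibromocarbene addition to C4/C10 and through the bicyclobutane to C5/C11; C7 is set by reagent-controlled Shi epoxidation, C9 trans to C7 by enolate hydroxylation, C8 by hydroxyl-directed reduction.
Key step: step 8

Numbering: target numbering is kept for all tricyclic intermediates; "3-desmethyllongipinane" is the target skeleton without the C3 methyl; the faces of the seven-membered ring are named after the cyclobutane carbon beneath them (in the target O7 is on the C4 face, O8 and O9 on the C11 face).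
Assumption: the facial senses of the Corey–Bakshi–Shibata reduction (step 1) and the Shi epoxidation (step 9) follow the usual models; if either is found reversed, the enantiomeric catalyst is used with no other change.

Step 1
Reactants: 1 3-methylcyclohex-2-en-1-one
Product: 2 (S)-3-methylcyclohex-2-en-1-ol
Conditions: (R)-2-methyl-CBS-oxazaborolidine (10 mol %), BH3·SMe2, THF, −20 °C; MeOH, then aqueous work-up
Reagents that add atoms: none
Why: Corey–Bakshi–Shibata reduction of a cyclic enone, in which the alkenyl carbon acts as the larger carbonyl substituent, so the (R)-catalyst should deliver hydride to the face giving the (S)-carbinol, the only source of absolute configuration for the ring system.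

Step 2
Reactants: 2 (S)-3-methylcyclohex-2-en-1-ol
Product: 3 (S)-triethyl[(3-methylcyclohex-2-en-1-yl)oxy]silane
Conditions: Et3SiCl, imidazole, CH2Cl2, 0 °C → rt
Reagents that add atoms: chlorotriethylsilane, CC[Si](Cl)(CC)CC
Why: Routine silylation of a secondary allylic alcohol installs the bulky group that directs the cyclopropanation and touches no stereocentre.

Step 3
Reactants: 3 (S)-triethyl[(3-methylcyclohex-2-en-1-yl)oxy]silane; 4 bromoform
Product: 6 (1S,2S,6S)-7,7-dibromo-6-methyl-2-(triethylsilyloxy)bicyclo[4.1.0]heptane, via dibromocarbene 5 (not isolated)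
Conditions: KOt-Bu, pentane, −20 → 0 °C
Reagents that add atoms: none
Why: Dibromocyclopropanation of an electron-rich trisubstituted alkene, in which the carbene should add anti to the allylic silyloxy group and so fix C4 and C10 from the carbinol centre; any syn adduct, which would lead into the enantiomeric series, is removed by chromatography here.

Step 4
Reactants: 6 (1S,2S,6S)-7,7-dibromo-6-methyl-2-(triethylsilyloxy)bicyclo[4.1.0]heptane
Product: 7 (1S,6S)-7,7-dibromo-6-methylbicyclo[4.1.0]heptan-2-one
Conditions: CrO3, H2SO4, acetone–H2O, 0 °C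
Reagents that add atoms: none
Why: Jones oxidation, in which the aqueous acid cleaves the triethylsilyl ether and H2CrO4 oxidises the freed carbinol in the same flask, while the gem-dibromocyclopropane tolerates both and the carbinol centre, no longer needed, is erased.

Step 5
Reactants: 7 (1S,6S)-7,7-dibromo-6-methylbicyclo[4.1.0]heptan-2-one
Product: 8 (1'S,6'S)-7',7'-dibromo-6'-methylspiro[1,3-dioxolane-2,2'-bicyclo[4.1.0]heptane]
Conditions: (Me3SiOCH2)2, Me3SiOTf (5 mol %), CH2Cl2, −78 → −20 °C
Reagents that add atoms: 1,2-bis(trimethylsilyloxy)ethane, C[Si](C)(C)OCCO[Si](C)(C)C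
Why: Noyori ketalisation under aprotic conditions protects the ketone against methyllithium and leaves the carbon next to C4 without hydrogen, so the carbenoid of step 6 can insert only on the C11 side.

Step 6
Reactants: 8 (1'S,6'S)-7',7'-dibromo-6'-methylspiro[1,3-dioxolane-2,2'-bicyclo[4.1.0]heptane]
Product: 10 1-methyltricyclo[4.1.0.0(2,7)]heptan-3-one ethylene ketal, via lithium carbenoid 9 (not isolated)
Conditions: MeLi, Et2O, −78 → 0 °C
Reagents that add atoms: none
Why: Bromine–lithium exchange and α-elimination give a cyclopropylidene carbenoid that inserts into the syn C–H bond of the neighbouring ring methylene (the standard route from 7,7-dibromonorcaranes to tricyclo[4.1.0.0(2,7)]heptanes); the ketal carbon blocks the other flank, the spiro ring holds the dioxolane O–CH2 groups away from the carbenoid carbon, and C5 and C11 can form only with the geometry of the fused bicyclobutane, whose central bond joins the methyl-bearing C10 and the hydrogen-bearing C5.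

Step 7
Reactants: 11 mesityl oxide (4-methylpent-3-en-2-one)
Product: 13 2-(tert-butyldimethylsilyloxy)-4-methylpenta-1,3-diene, via lithium dienolate 12 (not isolated)
Conditions: LiN(i-Pr)2, THF, −78 °C; then t-BuMe2SiCl, DMPU, −78 °C → rt
Reagents that add atoms: tert-butylchlorodimethylsilane, CC(C)(C)[Si](C)(C)Cl
Why: Kinetic deprotonation of the α'-methyl group and O-silylation of the cross-conjugated dienolate (silyl enol ether formation) give the 2-silyloxydiene without creating a stereocentre.

Step 8
Reactants: 10 1-methyltricyclo[4.1.0.0(2,7)]heptan-3-one ethylene ketal; 13 2-(tert-butyldimethylsilyloxy)-4-methylpenta-1,3-diene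
Product: 14 8-(tert-butyldimethylsilyloxy)-3-desmethyllongipin-7-en-3-one ethylene ketal (C4, C5, C10, C11 as in the target)
Conditions: 9,10-dicyanoanthracene (5 mol %), 2,6-di-tert-butylpyridine (0.2 equiv), 13 (3 equiv), MeCN–CH2Cl2, 427 nm LEDs, −20 °C
Reagents that add atoms: none
Why: Proposed new method: photoexcited 9,10-dicyanoanthracene takes one electron from the 10/13 pair (the p-rich central bond and the silyl dienol ether should be similarly easy to oxidise, so the hole is shared), C9 of the diene bonds to C10, the tertiary bridgehead that carries the positive charge, and the C5 cyclobutyl radical then adds to C6 of the silyloxyallyl cation before the dicyanoanthracene radical anion returns the electron and releases the silyl enol ether. The closest known reactions are photoredox and Lewis-acid formal cycloadditions of acyl- or aryl-activated bicyclobutanes, (4+3) variants with silyl dienol ethers among them, and the capture of alkylbicyclobutane radical cations by nucleophiles; an unactivated, bridged bicyclobutane has not been annulated in this way. The seven-membered ring closes stepwise, C9–C10 first and then C5–C6 by 7-endo attack of the radical on the allyl cation terminus. The configurations at C10 and C5 are fixed by the tricyclic frame: a four-carbon chain can span the two bridgeheads only over the convex face, because the C1–C3 bridge fills the concave one, so the C10 methyl and the C5 hydrogen end up turned toward that bridge as in the target, while C4 and C11 are carried over from 10. Three selectivities are needed: C9 must bond to C10 and not to C5 (argued from charge localisation at the methyl-bearing carbon and because the other pairing would have to join two quaternary carbons), closure must be (4+3) at C6 and not (3+2) at C8 (favoured by the lower strain of a bicyclo[4.1.1]octane and by formation of the stable enol-ether radical cation), and C9 must enter on the convex face although small nucleophiles are known to open such radical cations from the rear; here the rear of C10 is a neopentyl pocket closed by the bridge and the dioxolane, and a rear-side adduct could not cyclise.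

Step 9
Reactants: 14 8-(tert-butyldimethylsilyloxy)-3-desmethyllongipin-7-en-3-one ethylene ketal
Product: 16 (7S)-7-hydroxy-3-desmethyllongipinane-3,8-dione 3-ethylene ketal (hydroxyl on the C4 face), via silyloxy epoxide 15 (not isolated)
Conditions: L-fructose-derived Shi ketone (30 mol %), KHSO5 (as 2KHSO5·KHSO4·K2SO4), K2CO3, Bu4NHSO4, MeCN–(MeO)2CH2–aq. Na2B4O7 buffer (pH 10.5), 0 °C; then aq. citric acid, THF, 0 °C
Reagents that add atoms: potassium peroxymonosulfate, [K+].[O-]S(=O)(=O)OO
Why: Rubottom-type oxidation by Shi asymmetric epoxidation of the trisubstituted silyl enol ether, where the ring has little facial bias of its own (C1 and C3 are remote) and the chiral dioxirane decides; the L-fructose-derived ketone is chosen because, by analogy with 1-substituted cycloalkenes, it should put the oxygen on the C4 face, and mild acid then opens the silyloxy epoxide to the α-hydroxy ketone.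

Step 10
Reactants: 16 (7S)-7-hydroxy-3-desmethyllongipinane-3,8-dione 3-ethylene ketal
Product: 17 7-O-triethylsilyl ether of 16
Conditions: Et3SiOTf, 2,6-lutidine, CH2Cl2, −78 °C
Reagents that add atoms: triethylsilyl trifluoromethanesulfonate, CC[Si](CC)(CC)OS(=O)(=O)C(F)(F)F
Why: Silylation of the hindered neopentyl carbinol with a silyl triflate gives temporary protection and the bulky group that steers the next step.

Step 11
Reactants: 17 7-O-triethylsilyl ether of 16
Product: 19 9-hydroxy-7-(triethylsilyloxy)-3-desmethyllongipinane-3,8-dione 3-ethylene ketal (9-OH on the C11 face; trans to O7), via lithium enolate 18 (not isolated)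
Conditions: LiN(i-Pr)2, THF, −78 °C; then 2-(phenylsulfonyl)-3-phenyloxaziridine, −78 °C; aqueous work-up
Reagents that add atoms: 2-(phenylsulfonyl)-3-phenyloxaziridine, O=S(=O)(c1ccccc1)N1OC1c1ccccc1
Why: Enolate hydroxylation with the Davis oxaziridine, in which kinetic deprotonation should occur at C9 (C7 is the hindered, oxygen-bearing carbon) and the oxidant should approach the face away from the C7 silyloxy group, giving the 7,9-trans product.

Step 12
Reactants: 19 9-hydroxy-7-(triethylsilyloxy)-3-desmethyllongipinane-3,8-dione 3-ethylene ketal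
Product: 21 7-hydroxy-9-(tert-butyldimethylsilyloxy)-3-desmethyllongipinane-3,8-dione 3-ethylene ketal, via bis-silyl ether 20 (not isolated)
Conditions: t-BuMe2SiOTf, 2,6-lutidine, CH2Cl2, −78 → 0 °C; then PPTS, MeOH, rt
Reagents that add atoms: tert-butyldimethylsilyl trifluoromethanesulfonate, CC(C)(C)[Si](C)(C)OS(=O)(=O)C(F)(F)F
Why: Silylation of O9 as the robust tert-butyldimethylsilyl ether followed by selective acid methanolysis of the far more labile triethylsilyl ether frees O7 alone.

Step 13
Reactants: 21 7-hydroxy-9-(tert-butyldimethylsilyloxy)-3-desmethyllongipinane-3,8-dione 3-ethylene ketal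
Product: 22 7,8-dihydroxy-9-(tert-butyldimethylsilyloxy)-3-desmethyllongipinan-3-one ethylene ketal (O7 on the C4 face; O8 and O9 on the C11 face)
Conditions: Me4NBH(OAc)3, MeCN–AcOH, −30 °C
Reagents that add atoms: none
Why: Hydroxyl-directed reduction of Evans–Saksena type, in which the C7 hydroxyl binds boron and delivers hydride to its own face, also the face away from the C9 silyl ether, so the new C8 hydroxyl is anti to O7 and syn to O9 as in the target.

Step 14
Reactants: 22 7,8-dihydroxy-9-(tert-butyldimethylsilyloxy)-3-desmethyllongipinan-3-one ethylene ketal; 23 angelic acid ((Z)-2-methylbut-2-enoic acid), the first of the two equivalents that end up in the product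
Product: 25 7,8-bis(angeloyloxy)-9-(tert-butyldimethylsilyloxy)-3-desmethyllongipinan-3-one ethylene ketal, via mixed anhydride 24 (not isolated)
Conditions: 23 (3 equiv), 2,4,6-trichlorobenzoyl chloride (3 equiv), Et3N, toluene, rt; then 22, toluene, 80 °C
Reagents that add atoms: angelic acid (the second equivalent, delivered like the first as mixed anhydride 24), C/C=C(/C)C(=O)O
Why: Yamaguchi-type esterification through the 2,4,6-trichlorobenzoyl mixed anhydride without nucleophilic catalyst, the established way to make angelates without isomerisation to tiglates, should acylate both free hydroxyls, each taking its angeloyl group from a separate molecule of 24, while O9 stays silylated.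

Step 15
Reactants: 25 7,8-bis(angeloyloxy)-9-(tert-butyldimethylsilyloxy)-3-desmethyllongipinan-3-one ethylene ketal
Product: 26 7,8-bis(angeloyloxy)-9-(tert-butyldimethylsilyloxy)-3-desmethyllongipinan-3-one
Conditions: PPTS, acetone–H2O, 60 °C
Reagents that add atoms: water, O
Why: Acid-catalysed ketal hydrolysis with a mild pyridinium acid, which the hindered secondary silyl ether and the angelates should tolerate.

Step 16
Reactants: 26 7,8-bis(angeloyloxy)-9-(tert-butyldimethylsilyloxy)-3-desmethyllongipinan-3-one
Product: 28 7,8-bis(angeloyloxy)-9-(tert-butyldimethylsilyloxy)-3-desmethyllongipin-2-en-3-yl trifluoromethanesulfonate, via potassium enolate 27 (not isolated)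
Conditions: KN(SiMe3)2, THF, −78 °C; then PhNTf2, −78 → 0 °C; aq. NH4Cl
Reagents that add atoms: N-phenylbis(trifluoromethanesulfonimide), O=S(=O)(N(c1ccccc1)S(=O)(=O)C(F)(F)F)C(F)(F)F
Why: Kinetic enolisation and O-triflation give a single enol triflate because C4 is a bridgehead and only C2 can be deprotonated, and the ketone is far more acidic than the angelates.

Step 17
Reactants: 28 7,8-bis(angeloyloxy)-9-(tert-butyldimethylsilyloxy)-3-desmethyllongipin-2-en-3-yl trifluoromethanesulfonate
Product: 29 7,8-bis(angeloyloxy)-9-(tert-butyldimethylsilyloxy)longipin-2-ene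
Conditions: MeZnCl, Pd(PPh3)4 (5 mol %), THF, 50 °C
Reagents that add atoms: methylzinc chloride, C[Zn]Cl
Why: Negishi cross-coupling of the enol triflate with methylzinc chloride tolerates the esters and installs the C3 methyl with the double bond fixed at C2=C3.

Step 18
Reactants: 29 7,8-bis(angeloyloxy)-9-(tert-butyldimethylsilyloxy)longipin-2-ene
Product: 30 7,8-bis(angeloyloxy)-9-(tert-butyldimethylsilyloxy)longipin-2-en-1-one
Conditions: CrO3, 3,5-dimethylpyrazole, CH2Cl2, −20 °C
Reagents that add atoms: chromium trioxide, O=[Cr](=O)=O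
Why: Allylic oxidation with the chromium trioxide–dimethylpyrazole complex, the α-pinene-to-verbenone transformation on the same bicyclo[3.1.1]heptene subunit, should oxidise the ring methylene C1 in preference to the vinylic methyl, the bridgehead C4–H and the methyl groups of the electron-poor angelates.

Step 19
Reactants: 30 7,8-bis(angeloyloxy)-9-(tert-butyldimethylsilyloxy)longipin-2-en-1-one
Product: 31 (4R,5S,7S,8S,9S,10R,11R)-7,8-bis(angeloyloxy)-9-hydroxylongipin-2-en-1-one (target)
Conditions: HF·pyridine, pyridine, THF, 0 °C → rt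
Reagents that add atoms: none
Why: Desilylation with buffered hydrogen fluoride removes the silyl ether under mildly acidic conditions, avoiding the 8-to-9 acyl migration that basic fluoride could cause.

Compound list
1 | 3-methylcyclohex-2-en-1-one | CC1=CC(=O)CCC1 | starting material
2 | (S)-3-methylcyclohex-2-en-1-ol | CC1=C[C@@H](O)CCC1 | intermediate
3 | (S)-triethyl[(3-methylcyclohex-2-en-1-yl)oxy]silane | CC1=C[C@@H](O[Si](CC)(CC)CC)CCC1 | intermediate
4 | bromoform | BrC(Br)Br | starting material
5 | dibromocarbene | Br[C]Br | intermediate (not isolated)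
6 | (1S,2S,6S)-7,7-dibromo-6-methyl-2-(triethylsilyloxy)bicyclo[4.1.0]heptane (silyloxy anti to the cyclopropane) | C[C@]12CCC[C@H](O[Si](CC)(CC)CC)[C@H]1C2(Br)Br | intermediate
7 | (1S,6S)-7,7-dibromo-6-methylbicyclo[4.1.0]heptan-2-one | C[C@]12CCCC(=O)[C@H]1C2(Br)Br | intermediate
8 | (1'S,6'S)-7',7'-dibromo-6'-methylspiro[1,3-dioxolane-2,2'-bicyclo[4.1.0]heptane] | C[C@]12CCCC3(OCCO3)[C@H]1C2(Br)Br | intermediate
9 | 7'-bromo-7'-lithio carbenoid derived from 8 (either epimer at C7') | C[C@]12CCCC3(OCCO3)[C@H]1C2([Li])Br | intermediate (not isolated)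
10 | 1-methyltricyclo[4.1.0.0(2,7)]heptan-3-one ethylene ketal, enantiomer derived from (1'S,6'S)-8 (central bond between C10 with methyl and C5 with hydrogen; wing C4 next to the ketal carbon C3, wing C11 next to C1) | C[C@]12[C@@H]3[C@H]1[C@H]2CCC34OCCO4 | intermediate
11 | mesityl oxide (4-methylpent-3-en-2-one) | CC(=O)C=C(C)C | starting material
12 | lithium 4-methylpenta-1,3-dien-2-olate | C=C(O[Li])C=C(C)C | intermediate (not isolated)
13 | 2-(tert-butyldimethylsilyloxy)-4-methylpenta-1,3-diene | C=C(O[Si](C)(C)C(C)(C)C)C=C(C)C | intermediate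
14 | 8-(tert-butyldimethylsilyloxy)-3-desmethyllongipin-7-en-3-one ethylene ketal | CC(C)(C)[Si](C)(C)OC1=CC(C)(C)[C@@H]2[C@H]3CCC4(OCCO4)[C@@H]2[C@@]3(C)C1 | intermediate
15 | 7,8-epoxide of 14, oxygen on the C4 face | CC(C)(C)[Si](C)(C)O[C@]1(O2)[C@@H]2C(C)(C)[C@@H]3[C@H]4CCC5(OCCO5)[C@@H]3[C@@]4(C)C1 | intermediate (not isolated)
16 | (7S)-7-hydroxy-3-desmethyllongipinane-3,8-dione 3-ethylene ketal | O=C1[C@@H](O)C(C)(C)[C@@H]2[C@H]3CCC4(OCCO4)[C@@H]2[C@@]3(C)C1 | intermediate
17 | 7-O-triethylsilyl ether of 16 | O=C1[C@@H](O[Si](CC)(CC)CC)C(C)(C)[C@@H]2[C@H]3CCC4(OCCO4)[C@@H]2[C@@]3(C)C1 | intermediate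
18 | lithium C8(O)=C9 enolate of 17 | [Li]OC=1[C@@H](O[Si](CC)(CC)CC)C(C)(C)[C@@H]2[C@H]3CCC4(OCCO4)[C@@H]2[C@@]3(C)C=1 | intermediate (not isolated)
19 | 9-hydroxy-7-(triethylsilyloxy)-3-desmethyllongipinane-3,8-dione 3-ethylene ketal (O7 on the C4 face, O9 on the C11 face) | O=C1[C@@H](O[Si](CC)(CC)CC)C(C)(C)[C@@H]2[C@H]3CCC4(OCCO4)[C@@H]2[C@@]3(C)[C@@H]1O | intermediate
20 | 9-(tert-butyldimethylsilyloxy)-7-(triethylsilyloxy)-3-desmethyllongipinane-3,8-dione 3-ethylene ketal | O=C1[C@@H](O[Si](CC)(CC)CC)C(C)(C)[C@@H]2[C@H]3CCC4(OCCO4)[C@@H]2[C@@]3(C)[C@@H]1O[Si](C)(C)C(C)(C)C | intermediate (not isolated)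
21 | 7-hydroxy-9-(tert-butyldimethylsilyloxy)-3-desmethyllongipinane-3,8-dione 3-ethylene ketal | O=C1[C@@H](O)C(C)(C)[C@@H]2[C@H]3CCC4(OCCO4)[C@@H]2[C@@]3(C)[C@@H]1O[Si](C)(C)C(C)(C)C | intermediate
22 | 7,8-dihydroxy-9-(tert-butyldimethylsilyloxy)-3-desmethyllongipinan-3-one ethylene ketal (O7 on the C4 face; O8, O9 on the C11 face) | O[C@@H]1[C@@H](O)C(C)(C)[C@@H]2[C@H]3CCC4(OCCO4)[C@@H]2[C@@]3(C)[C@@H]1O[Si](C)(C)C(C)(C)C | intermediate
23 | angelic acid ((Z)-2-methylbut-2-enoic acid) | C/C=C(/C)C(=O)O | starting material
24 | angelic 2,4,6-trichlorobenzoic anhydride | C/C=C(/C)C(=O)OC(=O)c1c(Cl)cc(Cl)cc1Cl | intermediate (not isolated)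
25 | 7,8-bis(angeloyloxy)-9-(tert-butyldimethylsilyloxy)-3-desmethyllongipinan-3-one ethylene ketal | C/C=C(/C)C(=O)O[C@@H]1[C@@H](OC(=O)/C(C)=C\C)C(C)(C)[C@@H]2[C@H]3CCC4(OCCO4)[C@@H]2[C@@]3(C)[C@@H]1O[Si](C)(C)C(C)(C)C | intermediate
26 | 7,8-bis(angeloyloxy)-9-(tert-butyldimethylsilyloxy)-3-desmethyllongipinan-3-one | C/C=C(/C)C(=O)O[C@@H]1[C@@H](OC(=O)/C(C)=C\C)C(C)(C)[C@@H]2[C@H]3CCC(=O)[C@@H]2[C@@]3(C)[C@@H]1O[Si](C)(C)C(C)(C)C | intermediate
27 | potassium C2=C3 enolate of 26 | C/C=C(/C)C(=O)O[C@@H]1[C@@H](OC(=O)/C(C)=C\C)C(C)(C)[C@@H]2[C@H]3CC=C(O[K])[C@@H]2[C@@]3(C)[C@@H]1O[Si](C)(C)C(C)(C)C | intermediate (not isolated)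
28 | 7,8-bis(angeloyloxy)-9-(tert-butyldimethylsilyloxy)-3-desmethyllongipin-2-en-3-yl trifluoromethanesulfonate | C/C=C(/C)C(=O)O[C@@H]1[C@@H](OC(=O)/C(C)=C\C)C(C)(C)[C@@H]2[C@H]3CC=C(OS(=O)(=O)C(F)(F)F)[C@@H]2[C@@]3(C)[C@@H]1O[Si](C)(C)C(C)(C)C | intermediate
29 | 7,8-bis(angeloyloxy)-9-(tert-butyldimethylsilyloxy)longipin-2-ene | C/C=C(/C)C(=O)O[C@@H]1[C@@H](OC(=O)/C(C)=C\C)C(C)(C)[C@@H]2[C@H]3CC=C(C)[C@@H]2[C@@]3(C)[C@@H]1O[Si](C)(C)C(C)(C)C | intermediate
30 | 7,8-bis(angeloyloxy)-9-(tert-butyldimethylsilyloxy)longipin-2-en-1-one | C/C=C(/C)C(=O)O[C@@H]1[C@@H](OC(=O)/C(C)=C\C)C(C)(C)[C@@H]2[C@H]3C(=O)C=C(C)[C@@H]2[C@@]3(C)[C@@H]1O[Si](C)(C)C(C)(C)C | intermediate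
31 | (4R,5S,7S,8S,9S,10R,11R)-7,8-bis(angeloyloxy)-9-hydroxylongipin-2-en-1-one | C/C=C(/C)C(=O)O[C@@H]1[C@@H](OC(=O)/C(C)=C\C)C(C)(C)[C@@H]2[C@H]3C(=O)C=C(C)[C@@H]2[C@@]3(C)[C@@H]1O | target

Total steps: 19. Longest linear sequence: 18 steps (1–6, then 8–19); step 7 is a one-step side branch.

Steps most likely to fail

1. Step 8 (proposed new method). Three processes can defeat it: bond formation from the rear of the central bond, which puts the diene on the concave side where the ring cannot close; first bonding of C9 to C5 or closure at C8, giving (3+2) adducts across the enol double bond; and oxidative dimerisation or desilylation of the diene outrunning the annulation. The fallback uses the documented radical chemistry of this ring system, in which additions across the central bond run anti; it sets out from 10 and comes back at 14. Bicyclobutane 10 and allyl bromide under bromine-atom chain conditions ((Bu3Sn)2, light, benzene) should give the bromo allyl adduct F1: bromine enters C5 from the rear, and the tertiary C10 radical takes the allyl group on the open convex face, which puts C9 in place and turns the methyl toward the C1–C3 bridge. Wacker oxidation (PdCl2, CuCl, O2, DMF–H2O) gives the methyl ketone F2. Its kinetic lithium enolate, formed at the methyl group (LiN(i-Pr)2, THF, −78 °C), adds to acetone to give the β-hydroxy ketone F3, which is dehydrated (catalytic p-TsOH, 4 Å molecular sieves, benzene, rt) to the enone F4. Bu3SnH with AIBN, added slowly at high dilution, then generates the C5 radical, which closes 7-endo onto C6 (Giese cyclisation) from the only face the tether allows, leaving the C5 hydrogen toward the bridge and giving the ketone F5. Deprotonation of F5 with the lithium amide of bis(1-phenylethyl)amine (the enantiomer that removes a C7 proton) and silylation with t-BuMe2SiOTf returns the silyl enol ether 14.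

2. Step 14. Acylation may stall at the neopentyl C7 hydroxyl, the angelate may isomerise to the tiglate on prolonged heating, and the neighbouring silyl group may migrate. The fallback builds the Z-alkenes on the esters instead; it sets out from 22 and comes back at 25. Diol 22 is esterified with two equivalents of 2-[bis(2,2,2-trifluoroethoxy)phosphoryl]propanoic acid (DCC, DMAP, CH2Cl2) to the bis-phosphonate F6, and Still–Gennari olefination with acetaldehyde (KN(SiMe3)2, 18-crown-6, THF, −78 °C) converts both phosphonates into (Z)-2-methylbut-2-enoates, giving 25.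

3. Step 18. The allylic oxidation may be unselective (attack at the C3 methyl or at the angelate methyls) or over-oxidise a late, precious intermediate. The fallback makes the enone by carbonyl transposition with no C–H oxidation; it sets out from 26 and comes back at 30, replacing steps 16–18. Ketone 26 is dehydrogenated with IBX (DMSO, 70 °C) to the C1=C2 enone F7; MeLi with CeCl3 (THF, −78 °C) adds to the C3 carbonyl faster than to the hindered angelates, giving the tertiary allylic alcohol F8; pyridinium chlorochromate, C5H5NH[CrO3Cl] (CH2Cl2, rt), then effects the Dauben–Babler oxidative transposition to enone 30.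

Further compounds
F1 | step 8 | bromo allyl adduct of 10: C5–Br toward the C1–C3 bridge, C10–allyl on the convex face, C3 ethylene ketal | Br[C@H]1[C@H]2CCC3(OCCO3)[C@@H]1[C@@]2(C)CC=C
F2 | step 8 | methyl ketone from F1 (C10–CH2–CO–CH3) | Br[C@H]1[C@H]2CCC3(OCCO3)[C@@H]1[C@@]2(C)CC(C)=O
F3 | step 8 | β-hydroxy ketone from F2 and acetone (C10–CH2–CO–CH2–C(OH)Me2) | Br[C@H]1[C@H]2CCC3(OCCO3)[C@@H]1[C@@]2(C)CC(=O)CC(C)(C)O
F4 | step 8 | enone from F3 (C10–CH2–CO–CH=CMe2) | Br[C@H]1[C@H]2CCC3(OCCO3)[C@@H]1[C@@]2(C)CC(=O)C=C(C)C
F5 | step 8 | 3-desmethyllongipinane-3,8-dione 3-ethylene ketal | O=C1CC(C)(C)[C@@H]2[C@H]3CCC4(OCCO4)[C@@H]2[C@@]3(C)C1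
F6 | step 14 | 7,8-bis{2-[bis(2,2,2-trifluoroethoxy)phosphoryl]propanoate} of 22 | CC(C(=O)O[C@@H]1[C@@H](OC(=O)C(C)P(=O)(OCC(F)(F)F)OCC(F)(F)F)C(C)(C)[C@@H]2[C@H]3CCC4(OCCO4)[C@@H]2[C@@]3(C)[C@@H]1O[Si](C)(C)C(C)(C)C)P(=O)(OCC(F)(F)F)OCC(F)(F)F
F7 | step 18 | 7,8-bis(angeloyloxy)-9-(tert-butyldimethylsilyloxy)-3-desmethyllongipin-1-en-3-one | C/C=C(/C)C(=O)O[C@@H]1[C@@H](OC(=O)/C(C)=C\C)C(C)(C)[C@@H]2[C@H]3C=CC(=O)[C@@H]2[C@@]3(C)[C@@H]1O[Si](C)(C)C(C)(C)C
F8 | step 18 | 7,8-bis(angeloyloxy)-9-(tert-butyldimethylsilyloxy)longipin-1-en-3-ol (tertiary allylic alcohol, either C3 epimer) | C/C=C(/C)C(=O)O[C@@H]1[C@@H](OC(=O)/C(C)=C\C)C(C)(C)[C@@H]2[C@H]3C=CC(C)(O)[C@@H]2[C@@]3(C)[C@@H]1O[Si](C)(C)C(C)(C)C
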